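The ratio I would reckon with, and it fits your hunch that dying reagent matters, is the rate of making target over the fractional rate of loss of c_reagent: call it the reach, the target gained while c_reagent falls by a factor e.

| setting | gamma | theta | flask |
|---|---|---|---|
| substrate | 0.30 M | 0.30 M | 0.30 M |
| reagent | 0.36 M | 0.36 M | 0.360 M |
| free catalyst | 2 mM | 4.5 mM | 3.0 mM |
| remark | run made earlier | run made earlier |  |

| run | time / min | target / % | substrate / % |
|---|---|---|---|
| gamma | 6.00 | 0.5 | 99.3 |
| gamma | 15.0 | 1.5 | 97.9 |
| gamma | 30.0 | 3.1 | 96.9 |
| gamma | 50.0 | 4.0 | 95.6 |
| theta | 12.0 | 3.0 | 96.5 |
| theta | 25.0 | 4.9 | 93.3 |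
| theta | 40.0 | 7.6 | 92.4 |
| theta | 50.0 | 8.2 | 91.1 |

(readings scatter by 0.3 percentage points)

- apparent order in free catalyst when 10% of the substrate are converted (percent change of the rate of making target for one percent more free catalyst charged)
- apparent order in reagent when 10% of the substrate are converted (percent change of the rate of making target for one percent more reagent charged)

I assume that substrate and free catalyst stay at equilibrium with catalyst intermediate A, so that, with substrate near its charge, the rate of making target goes with the catalyst charged times c_reagent. I also assume that the loss to homo dimer outruns the use in the cycle. The reach then scales with the catalyst charged, not with the reagent charged, and the rate falls as exp(-target/reach).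

Two successive windows of a run give the reach: the target gained between their middles, over the logarithm of their rates. The gamma run reads 2.41% and the theta run 10.4%, a rough pair at this scatter. Taken per mM, averaged and scaled to the flask, they give a reach of 5.26%.

At conversion X the order in free catalyst is one plus X/reach, which for the flask at 10% is 2.90. The order in reagent is one, a guess since no run varied it. At a fixed charge of reagent, the time to X goes as exp(X/reach) minus one.

The forecast gives 2 (1.35 to 2.8) in free catalyst, lower than my figure, and 0.85 (0.5 to 1.05) in reagent, taking reagent loss “with a half-life near 45 min”.

The simulation gives 3.4 in free catalyst and 1.2 in reagent.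

    substrate + free catalyst ⇌ catalyst intermediate A (K = 2.90 /M, k = 0.350 /M/s)
    reagent + catalyst intermediate A → catalyst intermediate B (k = 0.0250 /M/s)
    catalyst intermediate B → free catalyst + target (k = 0.0430 /s)
    2 reagent → homo dimer (k = 0.00110 /M/s)

In the flask at 9.91 min, reagent goes to homo dimer 17 times faster than into catalyst intermediate B, and at 40.0 min the flask holds target at 4.96% with reagent at 32.7% of its charge, a reach of 4.44%. That reach puts the order in free catalyst at 3.25 against the simulated 3.4, and, scaled up for a second flask with twice the free catalyst, it puts the factor on the time to 10% at 0.245, where the simulated run gives 0.247.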